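Locants follow spiro[4.5]decane numbering: C1 = cyclopentane methine with the side chain, C4 = methyl-bearing carbon, C5 = spiro carbon, C6–C10 = six-membered ring (C7=C8 olefin, C8 ester-bearing, C9 carbinol).
Cuts: C8–CO2Me (back to a vinyl iodide); C9–H (back to an enone); the CH2–CH2 bond of the keto chain (back to an aldehyde and a ketophosphonate); then in one operation the C5–C1 ring bond and the C–H bond of the side-chain methine (retro-ene); last, the two olefin bonds of the tether.
Enabling feature: C5 stands 1,3 to oxygen-bearing C9 in the six-membered ring, and ring methylene C6 lies on the same cyclopentane face as the side-chain methine on C1. This pattern remains when the alkyl-bearing sp2 carbon of a 1-methoxy-5-alkylcyclohexa-1,4-diene bonds to the β carbon of an enoate held three carbons away and the doubly allylic ring CH2 gives a hydrogen to the α carbon.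
Forward order: the six-membered ring is the arene of 3'-methoxyacetophenone, dearomatised by Birch reduction. Two olefinations supply tether and enoate, and the ene step closes the cyclopentane. Hydrolysis, iodination and carbonylation dress the six-membered ring, and a third olefination completes the chain.
Stereochemistry: C4 comes from an iridium-catalysed asymmetric hydrogenation. C5, C1 and the side-chain methine are relayed from C4 in the ene transition state (allylic strain, cis fusion, Z-enoate geometry). C9 comes from a reagent-controlled CBS reduction.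

Key step: step 7

Assumption: the hand of the spiro phosphine-oxazoline ligand that leads to the S acid is inferred from closely related (E)-4-arylpent-3-enoic acids and is to be confirmed by the sign of optical rotation before material is carried on; both phosphonate reagents are taken as catalogue items.

Step 1
Reactants: 1 3'-methoxyacetophenone; 2 (2-carboxyethyl)triphenylphosphonium bromide
Product: 4 (E)-4-(3-methoxyphenyl)pent-3-enoic acid, via carboxylate ylide 3 (not isolated)
Conditions: 2 (1.3 equiv), KOtBu (2.7 equiv), THF, 0 °C; then 1, 0 °C to reflux; 1 M HCl work-up; E isomer crystallised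
Reagents that add atoms: none
Why: Wittig olefination of an aryl methyl ketone with the carboxylate-bearing ylide (two equivalents of base per salt, so the acid travels as its potassium salt) is an established entry to 4-arylpent-3-enoic acids and favours the E olefin, which is freed from the Z isomer by crystallisation because olefin geometry decides the sense of step 2.

Step 2
Reactants: 4 (E)-4-(3-methoxyphenyl)pent-3-enoic acid
Product: 5 (S)-4-(3-methoxyphenyl)pentanoic acid
Conditions: H2 (6 atm), [Ir(cod)(L*)][B(3,5-(CF3)2C6H3)4] (0.5 mol %; L* = 7-(diarylphosphino)-7'-(4,5-dihydrooxazol-2-yl)-1,1'-spirobiindane, antipode chosen for S), Et3N (0.5 equiv), MeOH, 25–45 °C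
Reagents that add atoms: none
Why: In this carboxylate-directed iridium-catalysed asymmetric hydrogenation of a β,γ-unsaturated acid, the carboxylate binds the cationic iridium centre and the spiro ligand pocket admits only one face of the E trisubstituted olefin, which sets the benzylic stereocentre (later C4) as S.

Step 3
Reactants: 5 (S)-4-(3-methoxyphenyl)pentanoic acid
Product: 6 (S)-4-(3-methoxyphenyl)pentan-1-ol
Conditions: LiAlH4, THF, 0 °C to rt; H2O/aq NaOH work-up
Reagents that add atoms: none
Why: Lithium aluminium hydride reduction of a carboxylic acid to the primary alcohol leaves the anisole ring and the remote, non-enolisable stereocentre untouched.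

Step 4
Reactants: 6 (S)-4-(3-methoxyphenyl)pentan-1-ol
Product: 7 (S)-4-(5-methoxycyclohexa-1,4-dien-1-yl)pentan-1-ol
Conditions: Li (6 equiv), NH3(l)/THF/t-BuOH, −78 to −33 °C; MeOH quench; NH3 evaporated; H2O/Et2O, dried over K2CO3
Reagents that add atoms: none
Why: Birch reduction of a 3-alkylanisole keeps both donor substituents on residual double bonds, so the ring is protonated between them and para to that position and gives the 1-methoxy-5-alkylcyclohexa-1,4-diene, whose enol ether and skipped diene persist while the work-up stays basic.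

Step 5
Reactants: 7 (S)-4-(5-methoxycyclohexa-1,4-dien-1-yl)pentan-1-ol
Product: 8 (S)-4-(5-methoxycyclohexa-1,4-dien-1-yl)pentanal
Conditions: SO3·pyridine (3 equiv), DMSO, Et3N (6 equiv), CH2Cl2, 0 °C; aq NaHCO3 work-up; Et3N-deactivated silica
Reagents that add atoms: none
Why: Parikh-Doering oxidation runs in excess triethylamine and releases neither acid nor electrophilic halogen, so the primary alcohol should reach the aldehyde without hydrolysis, conjugation or aromatisation of the methoxydiene.

Step 6
Reactants: 8 (S)-4-(5-methoxycyclohexa-1,4-dien-1-yl)pentanal; 9 methyl 2-[bis(2,2,2-trifluoroethoxy)phosphoryl]propanoate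
Product: 11 methyl (2Z,6S)-6-(5-methoxycyclohexa-1,4-dien-1-yl)-2-methylhept-2-enoate, via potassium phosphonate carbanion 10 (not isolated)
Conditions: 9 (1.2 equiv), KN(SiMe3)2 (1.15 equiv), 18-crown-6 (3 equiv), THF, −78 °C; then 8, −78 °C; aq NaHCO3 quench
Reagents that add atoms: none
Why: In the Still-Gennari variant of the Horner-Wadsworth-Emmons reaction the electron-poor trifluoroethyl phosphonate with a dissociated potassium counter-ion eliminates under kinetic control and gives the Z trisubstituted enoate (ester cis to the chain) from unbranched aliphatic aldehydes, under basic conditions that the enol ether tolerates.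

Step 7
Reactants: 11 methyl (2Z,6S)-6-(5-methoxycyclohexa-1,4-dien-1-yl)-2-methylhept-2-enoate
Product: 12 methyl (2S)-2-[(1R,4S,5S)-9-methoxy-4-methylspiro[4.5]deca-6,8-dien-1-yl]propanoate
Conditions: degassed toluene (0.01 M), BHT (0.1 equiv), 2,6-di-tert-butyl-4-methylpyridine (0.2 equiv), base-washed and silylated sealed tube, 200 °C (window 180–230 °C)
Reagents that add atoms: none
Why: Proposed new method: a concerted, suprafacial six-centre ene reaction is expected in which the alkyl-bearing diene carbon bonds to the enoate β carbon, the ring CH2 flanked by the two olefinic CH groups passes its hydrogen on the same face to the enoate α carbon, and the ring double bond slides into conjugation with the enol ether. The closest known reaction types are thermal type 1 intramolecular ene cyclisations of 1,6-dienes onto enoates, ene spirocyclisations of 1-alkylcyclohexenes to spiro[4.5]decenes and hydrogen donation by cyclohexa-1,4-dienes to activated enophiles; untested is a Birch-derived methoxydiene as the tethered donor, which should help because the C–H bond broken is doubly allylic and weak, the product gains a conjugated 1-methoxydiene, and the new quaternary carbon blocks aromatisation. The cyclopentane, the only ring formed, closes in a 5-exo mode with respect to both π bonds. For C5, the S stereocentre of the tether keeps its C–H bond eclipsed with the reacting ring double bond (allylic strain), so the chain rises from one diene face and the methyl lies on the other, away from the six-centre array; for C1, the bicyclic transition state can only be cis-fused, which puts the propanoate branch on the cyclopentane face of the hydrogen-donating arm C6=C7; for the side-chain methine, carbon and hydrogen add to the same face of the Z-enoate, so the E isomer would give the epimer. The step needs five-ring closure at the substituted carbon rather than six-ring closure at the neighbouring CH, which the three-carbon tether and the match of the electrophilic β carbon with the more substituted olefin terminus secure; it also needs the ene path to outrun transfer hydrogenation with aromatisation and acid-induced diene conjugation followed by cycloaddition, which dilution, exclusion of oxygen, the radical inhibitor, the hindered base and base-washed glass secure.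

Step 8
Reactants: 12 methyl (2S)-2-[(1R,4S,5S)-9-methoxy-4-methylspiro[4.5]deca-6,8-dien-1-yl]propanoate
Product: 13 methyl (2S)-2-[(1R,4S,5S)-4-methyl-9-oxospiro[4.5]dec-7-en-1-yl]propanoate
Conditions: 1 M HCl, THF, 0 °C to rt
Reagents that add atoms: water, O
Why: Acid hydrolysis of a 1-methoxy-1,3-diene (protonation, addition of water, loss of methanol) under equilibrating conditions gives the cyclohex-2-enone, the only conjugated isomer possible because C10 is attached to the quaternary carbon, and dilute acid at room temperature spares the methyl ester and its α stereocentre.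

Step 9
Reactants: 13 methyl (2S)-2-[(1R,4S,5S)-4-methyl-9-oxospiro[4.5]dec-7-en-1-yl]propanoate
Product: 14 methyl (2S)-2-[(1R,4S,5S)-8-iodo-4-methyl-9-oxospiro[4.5]dec-7-en-1-yl]propanoate
Conditions: I2 (2 equiv), pyridine/CH2Cl2 1:1, 0 °C to rt; aq Na2S2O3 work-up
Reagents that add atoms: iodine, II
Why: In this Baylis-Hillman-type α-iodination of a cyclic enone, pyridine adds reversibly to the unhindered β carbon, the resulting enolate is iodinated and pyridine is expelled, so iodine ends only on the α-vinylic carbon C8.

Step 10
Reactants: 14 methyl (2S)-2-[(1R,4S,5S)-8-iodo-4-methyl-9-oxospiro[4.5]dec-7-en-1-yl]propanoate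
Product: 15 methyl (2S)-2-[(1R,4S,5S,9S)-9-hydroxy-8-iodo-4-methylspiro[4.5]dec-7-en-1-yl]propanoate
Conditions: (R)-1-methyl-3,3-diphenyltetrahydro-1H,3H-pyrrolo[1,2-c][1,3,2]oxazaborole ((R)-Me-CBS, 0.3 equiv), BH3·SMe2 (1.0 equiv), THF, −30 °C; MeOH quench, aqueous work-up
Reagents that add atoms: none
Why: In the Corey-Bakshi-Shibata reduction, for which 2-halocycloalkenones are among the best substrates, the iodovinyl arm acts as the large group and the C10 methylene as the small one, so the (R)-oxazaborolidine should deliver hydride to the face that gives the 9S carbinol under reagent control, while the ester is inert to borane at this temperature.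

Step 11
Reactants: 15 methyl (2S)-2-[(1R,4S,5S,9S)-9-hydroxy-8-iodo-4-methylspiro[4.5]dec-7-en-1-yl]propanoate
Product: 16 methyl (2S)-2-[(1R,4S,5S,9S)-9-(tert-butyldimethylsilyloxy)-8-iodo-4-methylspiro[4.5]dec-7-en-1-yl]propanoate
Conditions: TBSOTf (1.3 equiv), 2,6-lutidine (2 equiv), CH2Cl2, 0 °C
Reagents that add atoms: tert-butyldimethylsilyl triflate, CC(C)(C)[Si](C)(C)OS(=O)(=O)C(F)(F)F
Why: Standard silylation of a hindered secondary allylic alcohol with the silyl triflate and a non-nucleophilic base masks the hydroxyl for the hydride, base and palladium steps that follow and touches no stereocentre.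

Step 12
Reactants: 16 methyl (2S)-2-[(1R,4S,5S,9S)-9-(tert-butyldimethylsilyloxy)-8-iodo-4-methylspiro[4.5]dec-7-en-1-yl]propanoate
Product: 18 (2S)-2-[(1R,4S,5S,9S)-9-(tert-butyldimethylsilyloxy)-8-iodo-4-methylspiro[4.5]dec-7-en-1-yl]propanal, via aluminium hemiacetal 17 (not isolated)
Conditions: i-Bu2AlH (1.1 equiv), CH2Cl2, −78 °C; MeOH at −78 °C, then aq potassium sodium tartrate
Reagents that add atoms: none
Why: In the partial reduction of a methyl ester with one equivalent of diisobutylaluminium hydride, the tetrahedral aluminium hemiacetal of this α-branched, hindered ester holds at −78 °C and collapses to the aldehyde only on quenching, and the vinyl iodide and silyl ether are inert.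

Step 13
Reactants: 18 (2S)-2-[(1R,4S,5S,9S)-9-(tert-butyldimethylsilyloxy)-8-iodo-4-methylspiro[4.5]dec-7-en-1-yl]propanal; 19 dimethyl (3-methyl-2-oxobutyl)phosphonate
Product: 21 (4E,6R)-6-[(1R,4S,5S,9S)-9-(tert-butyldimethylsilyloxy)-8-iodo-4-methylspiro[4.5]dec-7-en-1-yl]-2-methylhept-4-en-3-one, via lithium phosphonate carbanion 20 (not isolated)
Conditions: 19 (1.5 equiv), LiCl (1.6 equiv), i-Pr2NEt (1.5 equiv), MeCN, rt
Reagents that add atoms: none
Why: In the Horner-Wadsworth-Emmons olefination under Masamune-Roush conditions, lithium chelation makes the β-ketophosphonate acidic enough for a tertiary amine, so the E-enone forms without epimerising the α-methyl aldehyde (the descriptor of that carbon changes to R only through the priority rules).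

Step 14
Reactants: 21 (4E,6R)-6-[(1R,4S,5S,9S)-9-(tert-butyldimethylsilyloxy)-8-iodo-4-methylspiro[4.5]dec-7-en-1-yl]-2-methylhept-4-en-3-one
Product: 22 methyl (1R,4S,5S,9S)-9-(tert-butyldimethylsilyloxy)-4-methyl-1-[(2R,3E)-6-methyl-5-oxohept-3-en-2-yl]spiro[4.5]dec-7-ene-8-carboxylate
Conditions: CO (1 atm), Pd(OAc)2 (5 mol %), PPh3 (15 mol %), Et3N (3 equiv), MeOH/DMF 1:2, 50 °C
Reagents that add atoms: carbon monoxide, [C-]#[O+]; methanol, CO
Why: Palladium-catalysed alkoxycarbonylation of a vinyl iodide (oxidative addition to zerovalent palladium, CO insertion, methanolysis of the acylpalladium species) turns the carbon-iodine bond at C8 into the methyl enoate without moving the ring olefin, CO insertion being faster than any Heck reaction with the remote enone.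

Step 15
Reactants: 22 methyl (1R,4S,5S,9S)-9-(tert-butyldimethylsilyloxy)-4-methyl-1-[(2R,3E)-6-methyl-5-oxohept-3-en-2-yl]spiro[4.5]dec-7-ene-8-carboxylate
Product: 23 methyl (1R,4S,5S,9S)-9-(tert-butyldimethylsilyloxy)-4-methyl-1-[(2R)-6-methyl-5-oxoheptan-2-yl]spiro[4.5]dec-7-ene-8-carboxylate
Conditions: [(Ph3P)CuH]6 (0.35 equiv), H2O (5 equiv), degassed toluene, rt
Reagents that add atoms: none
Why: In this conjugate reduction with the Stryker reagent, the hydride of monovalent copper adds much faster to the unhindered, disubstituted acyclic enone than to the less electrophilic, α-substituted ring enoate shielded by the silyl ether, and water protonates the copper enolate so that only the saturated isopropyl ketone results.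

Step 16
Reactants: 23 methyl (1R,4S,5S,9S)-9-(tert-butyldimethylsilyloxy)-4-methyl-1-[(2R)-6-methyl-5-oxoheptan-2-yl]spiro[4.5]dec-7-ene-8-carboxylate
Product: 24 methyl (1R,4S,5S,9S)-9-hydroxy-4-methyl-1-[(2R)-6-methyl-5-oxoheptan-2-yl]spiro[4.5]dec-7-ene-8-carboxylate (CNP0116894.1)
Conditions: HF·pyridine, pyridine, THF, 0 °C to rt (polyethylene vessel); aq NaHCO3
Reagents that add atoms: none
Why: Fluoride-mediated cleavage of the silyl ether under buffered, weakly acidic conditions frees the 9S alcohol without elimination, olefin migration or epimerisation in the hydroxy enoate.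

Compound list
1 | 3'-methoxyacetophenone | COc1cccc(c1)C(C)=O | starting material
2 | (2-carboxyethyl)triphenylphosphonium bromide | OC(=O)CC[P+](c1ccccc1)(c1ccccc1)c1ccccc1.[Br-] | starting material
3 | potassium 3-(triphenylphosphoranylidene)propanoate (carboxylate ylide) | [K+].[O-]C(=O)CC=P(c1ccccc1)(c1ccccc1)c1ccccc1 | intermediate
4 | (E)-4-(3-methoxyphenyl)pent-3-enoic acid | COc1cccc(c1)/C(C)=C/CC(O)=O | intermediate
5 | (S)-4-(3-methoxyphenyl)pentanoic acid | OC(=O)CC[C@@H](c1cccc(OC)c1)C | intermediate
6 | (S)-4-(3-methoxyphenyl)pentan-1-ol | OCCC[C@@H](c1cccc(OC)c1)C | intermediate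
7 | (S)-4-(5-methoxycyclohexa-1,4-dien-1-yl)pentan-1-ol | OCCC[C@@H](C1=CCC=C(OC)C1)C | intermediate
8 | (S)-4-(5-methoxycyclohexa-1,4-dien-1-yl)pentanal | O=CCC[C@@H](C1=CCC=C(OC)C1)C | intermediate
9 | methyl 2-[bis(2,2,2-trifluoroethoxy)phosphoryl]propanoate | COC(=O)C(C)P(=O)(OCC(F)(F)F)OCC(F)(F)F | starting material
10 | potassium carbanion of 9 | [K+].COC(=O)[C-](C)P(=O)(OCC(F)(F)F)OCC(F)(F)F | intermediate
11 | methyl (2Z,6S)-6-(5-methoxycyclohexa-1,4-dien-1-yl)-2-methylhept-2-enoate | COC(=O)/C(C)=C\CC[C@@H](C1=CCC=C(OC)C1)C | intermediate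
12 | methyl (2S)-2-[(1R,4S,5S)-9-methoxy-4-methylspiro[4.5]deca-6,8-dien-1-yl]propanoate | COC1=CC=C[C@@]2(C1)[C@@H]([C@H](C)C(=O)OC)CC[C@@H]2C | intermediate
13 | methyl (2S)-2-[(1R,4S,5S)-4-methyl-9-oxospiro[4.5]dec-7-en-1-yl]propanoate | O=C1C=CC[C@@]2(C1)[C@@H]([C@H](C)C(=O)OC)CC[C@@H]2C | intermediate
14 | methyl (2S)-2-[(1R,4S,5S)-8-iodo-4-methyl-9-oxospiro[4.5]dec-7-en-1-yl]propanoate | O=C1C(I)=CC[C@@]2(C1)[C@@H]([C@H](C)C(=O)OC)CC[C@@H]2C | intermediate
15 | methyl (2S)-2-[(1R,4S,5S,9S)-9-hydroxy-8-iodo-4-methylspiro[4.5]dec-7-en-1-yl]propanoate | IC1=CC[C@@]2(C[C@@H]1O)[C@@H]([C@H](C)C(=O)OC)CC[C@@H]2C | intermediate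
16 | methyl (2S)-2-[(1R,4S,5S,9S)-9-(tert-butyldimethylsilyloxy)-8-iodo-4-methylspiro[4.5]dec-7-en-1-yl]propanoate | IC1=CC[C@@]2(C[C@@H]1O[Si](C)(C)C(C)(C)C)[C@@H]([C@H](C)C(=O)OC)CC[C@@H]2C | intermediate
17 | diisobutylaluminium hemiacetal of 16 (hemiacetal carbon undefined) | IC1=CC[C@@]2(C[C@@H]1O[Si](C)(C)C(C)(C)C)[C@@H]([C@H](C)C(OC)O[Al](CC(C)C)CC(C)C)CC[C@@H]2C | intermediate
18 | (2S)-2-[(1R,4S,5S,9S)-9-(tert-butyldimethylsilyloxy)-8-iodo-4-methylspiro[4.5]dec-7-en-1-yl]propanal | IC1=CC[C@@]2(C[C@@H]1O[Si](C)(C)C(C)(C)C)[C@@H]([C@H](C)C=O)CC[C@@H]2C | intermediate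
19 | dimethyl (3-methyl-2-oxobutyl)phosphonate | COP(=O)(OC)CC(=O)C(C)C | starting material
20 | lithium carbanion of 19 | [Li+].COP(=O)(OC)[CH-]C(=O)C(C)C | intermediate
21 | (4E,6R)-6-[(1R,4S,5S,9S)-9-(tert-butyldimethylsilyloxy)-8-iodo-4-methylspiro[4.5]dec-7-en-1-yl]-2-methylhept-4-en-3-one | IC1=CC[C@@]2(C[C@@H]1O[Si](C)(C)C(C)(C)C)[C@@H]([C@H](C)/C=C/C(=O)C(C)C)CC[C@@H]2C | intermediate
22 | methyl (1R,4S,5S,9S)-9-(tert-butyldimethylsilyloxy)-4-methyl-1-[(2R,3E)-6-methyl-5-oxohept-3-en-2-yl]spiro[4.5]dec-7-ene-8-carboxylate | COC(=O)C1=CC[C@@]2(C[C@@H]1O[Si](C)(C)C(C)(C)C)[C@@H]([C@H](C)/C=C/C(=O)C(C)C)CC[C@@H]2C | intermediate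
23 | methyl (1R,4S,5S,9S)-9-(tert-butyldimethylsilyloxy)-4-methyl-1-[(2R)-6-methyl-5-oxoheptan-2-yl]spiro[4.5]dec-7-ene-8-carboxylate | COC(=O)C1=CC[C@@]2(C[C@@H]1O[Si](C)(C)C(C)(C)C)[C@@H]([C@H](C)CCC(=O)C(C)C)CC[C@@H]2C | intermediate
24 | methyl (1R,4S,5S,9S)-9-hydroxy-4-methyl-1-[(2R)-6-methyl-5-oxoheptan-2-yl]spiro[4.5]dec-7-ene-8-carboxylate (CNP0116894.1) | COC(=O)C1=CC[C@@]2(C[C@@H]1O)[C@@H]([C@H](C)CCC(=O)C(C)C)CC[C@@H]2C | target

Total step count: 16. Longest linear sequence: 16 steps (1 to 24).

Steps most likely to fail

Step 7 (ene spirocyclisation). Several processes could defeat it: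
- The α-methyl group has to sit over the diene in the transition state, so the reaction may need temperatures at which the skipped diene loses hydrogen to the enoate and rearomatises.
- Traces of acid may conjugate the diene and open a cycloaddition path.
- The Z-enoate may isomerise thermally, which would erode the side-chain methine.
- The facial bias exerted by the C4 methyl group may be modest.

A 1,5-hydrogen shift within the product diene would be harmless, because hydrolysis converges on 13.

The fallback sets out from 7 and rejoins the route at 13. It replaces the untested methoxydiene donor by a plain 1-alkylcyclohexene, the donor class for which thermal ene spirocyclisation onto a tethered enoate is established. Exchange of the enol ether of 7 with ethylene glycol (catalytic pyridinium p-toluenesulfonate, CH2Cl2, rt) should give, with the trisubstituted olefin left in its β,γ position, the ketal alcohol (S)-4-(1,4-dioxaspiro[4.5]dec-7-en-7-yl)pentan-1-ol F1. Parikh-Doering oxidation then gives the aldehyde (S)-4-(1,4-dioxaspiro[4.5]dec-7-en-7-yl)pentanal F2. Still-Gennari olefination with 9 gives the Z-enoate methyl (2Z,6S)-6-(1,4-dioxaspiro[4.5]dec-7-en-7-yl)-2-methylhept-2-enoate F3. This substrate cannot aromatise and carries no enol ether, so it can be held at the roughly 280 °C (sealed tube, toluene, BHT) that monoene donors require. It should close through the same cis-fused transition state to the spiro ketal methyl (2S)-2-[(1R,4S,5S)-9,9-(ethylenedioxy)-4-methylspiro[4.5]dec-6-en-1-yl]propanoate F4. Treatment with 1 M HCl in THF removes the ketal to the β,γ-unsaturated ketone methyl (2S)-2-[(1R,4S,5S)-4-methyl-9-oxospiro[4.5]dec-6-en-1-yl]propanoate F5, which moves into conjugation under the same acid and gives 13.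

Step 10 (CBS reduction). The catalyst preference may be opposed by the intrinsic facial bias of the spiro ring (a mismatched pairing), or uncatalysed borane reduction may compete. Either would lower the selectivity at C9.

The fallback sets out from 14 and returns at 15. It replaces reagent control by separation and inversion. Luche reduction (NaBH4, CeCl3·7H2O, MeOH, −78 °C) gives 15 together with its epimer methyl (2S)-2-[(1R,4S,5S,9R)-9-hydroxy-8-iodo-4-methylspiro[4.5]dec-7-en-1-yl]propanoate F6; the two are diastereomers and are separated by chromatography. Mitsunobu inversion of the unwanted epimer (4-nitrobenzoic acid, PPh3, DIAD, THF, 0 °C) gives the ester methyl (2S)-2-[(1R,4S,5S,9S)-8-iodo-4-methyl-9-(4-nitrobenzoyloxy)spiro[4.5]dec-7-en-1-yl]propanoate F7. Brief methanolysis (K2CO3, MeOH, 0 °C), degenerate for the side-chain methyl ester, releases 15.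

Step 12 (partial ester reduction). The aluminium hemiacetal may collapse early, which leads to over-reduction. A sluggish reaction at the hindered ester may leave mixtures, and the α-methyl aldehyde may epimerise during a prolonged work-up.

The fallback sets out from 16 and returns at 18. It abandons the partial reduction for a redox detour. Excess i-Bu2AlH (2.5 equiv, CH2Cl2, −78 to 0 °C) takes the ester fully to the primary alcohol (2S)-2-[(1R,4S,5S,9S)-9-(tert-butyldimethylsilyloxy)-8-iodo-4-methylspiro[4.5]dec-7-en-1-yl]propan-1-ol F8. Oxidation with Dess-Martin periodinane buffered with NaHCO3 (CH2Cl2, 0 °C) gives 18, which is used at once in step 13.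

Further compounds
F1 | step 7 | (S)-4-(1,4-dioxaspiro[4.5]dec-7-en-7-yl)pentan-1-ol | OCCC[C@@H](C1=CCCC2(C1)OCCO2)C
F2 | step 7 | (S)-4-(1,4-dioxaspiro[4.5]dec-7-en-7-yl)pentanal | O=CCC[C@@H](C1=CCCC2(C1)OCCO2)C
F3 | step 7 | methyl (2Z,6S)-6-(1,4-dioxaspiro[4.5]dec-7-en-7-yl)-2-methylhept-2-enoate | COC(=O)/C(C)=C\CC[C@@H](C1=CCCC2(C1)OCCO2)C
F4 | step 7 | methyl (2S)-2-[(1R,4S,5S)-9,9-(ethylenedioxy)-4-methylspiro[4.5]dec-6-en-1-yl]propanoate | O1CCOC12CC=C[C@@]3(C2)[C@@H]([C@H](C)C(=O)OC)CC[C@@H]3C
F5 | step 7 | methyl (2S)-2-[(1R,4S,5S)-4-methyl-9-oxospiro[4.5]dec-6-en-1-yl]propanoate | O=C1CC=C[C@@]2(C1)[C@@H]([C@H](C)C(=O)OC)CC[C@@H]2C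
F6 | step 10 | methyl (2S)-2-[(1R,4S,5S,9R)-9-hydroxy-8-iodo-4-methylspiro[4.5]dec-7-en-1-yl]propanoate | IC1=CC[C@@]2(C[C@H]1O)[C@@H]([C@H](C)C(=O)OC)CC[C@@H]2C
F7 | step 10 | methyl (2S)-2-[(1R,4S,5S,9S)-8-iodo-4-methyl-9-(4-nitrobenzoyloxy)spiro[4.5]dec-7-en-1-yl]propanoate | IC1=CC[C@@]2(C[C@@H]1OC(=O)c3ccc(cc3)[N+]([O-])=O)[C@@H]([C@H](C)C(=O)OC)CC[C@@H]2C
F8 | step 12 | (2S)-2-[(1R,4S,5S,9S)-9-(tert-butyldimethylsilyloxy)-8-iodo-4-methylspiro[4.5]dec-7-en-1-yl]propan-1-ol | IC1=CC[C@@]2(C[C@@H]1O[Si](C)(C)C(C)(C)C)[C@@H]([C@H](C)CO)CC[C@@H]2C
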